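**Retrosynthetic overview**

1. Feature used: in the bicyclo[3.2.1]oct-2-en-8-one core the quaternary bridgehead C1 (allyl) is bonded to C8 and to C7 of the two-carbon bridge, and its neighbour C2 lies next to the oxygenated C3. Returning C7 from C1 to C2 (retro 1,2-vinyl shift) opens the five-membered ring C1–C7–C6–C5–C8 to a bicyclo[2.2.2]oct-5-ene with a tertiary radical at the allyl-bearing carbon.
2. 21 ⇐ 20 (C4 carbonyl reduction) ⇐ 19 (C8 ketal hydrolysis) ⇐ 18 (O-methylation) ⇐ 14 (C4 oxygenation of the C3 ketone) ⇐ 12 + 13 (exo hydroarylation of C6=C7).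
3. 12 ⇐ 9 (radical 1,2-vinyl shift, forms C1–C7) ⇐ 8 ⇐ 7 ⇐ 5 + 6.
4. 5 ⇐ racemic 4 (lipase resolution) ⇐ 3 + 2 (Diels–Alder) ⇐ 1 (oxidative dearomatisation).
5. Ring order: bicyclo[2.2.2]octene in step 1, then the bicyclo[3.2.1]octene by the shift in step 6; no ring is formed afterwards.

Key step: step 6

Remarks on the chemistry:
- Assumption: the lipase follows the Kazlauskas rule and hydrolyses the (7R)-acetate. If its preference is the reverse, the unreacted acetate is taken into step 3 unchanged, because excess allylmagnesium bromide removes the acetyl group in the same operation.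
- Locants of the bridged compounds follow the target numbering (C1 allyl bridgehead, C2–C4 three-carbon bridge, C5 bridgehead, C6 aryl, C7 methyl, C8 one-carbon bridge) and, for the bicyclo[2.2.2] series, the numbering of oxalate 9. The SMILES in the compound list define the configurations.

**Route**

Step 1
Reactants: 1 2-methoxy-5-methylphenol; 2 vinyl acetate
Product: 4 (1RS,4RS,7RS)-3,3-dimethoxy-6-methyl-2-oxobicyclo[2.2.2]oct-5-en-7-yl acetate (racemate; acetoxy syn to the C5=C6 bridge), via masked o-benzoquinone 3 (not isolated)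
Conditions: PhI(OAc)2 (1.1 equiv), MeOH/vinyl acetate (large excess of 2), 1 added slowly, 0 °C → rt
Reagents that add atoms: methanol (CO); vinyl acetate 2 (C=COC(C)=O)
Why: Oxidative dearomatisation of the guaiacol gives dienone 3, which is trapped as it forms in an inverse-electron-demand Diels–Alder reaction by the excess dienophile before it can dimerise; the oxygenated dienophile carbon bonds to the dienone α-carbon (the usual "ortho" regiochemistry of these dienones) and the acetoxy group takes the endo position syn to the new alkene, the adduct being racemic.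

Step 2
Reactants: 4 racemic acetate
Product: 5 (1R,4R,7R)-7-hydroxy-3,3-dimethoxy-6-methylbicyclo[2.2.2]oct-5-en-2-one
Conditions: Burkholderia cepacia lipase (Amano PS), pH 7 phosphate buffer/acetone, 30 °C, stopped near half conversion; chromatography
Reagents that add atoms: none
Why: Lipase-catalysed enantioselective hydrolysis (kinetic resolution of a secondary acetate): in the (7R)-acetate the large bridgehead and the medium methylene substituent are placed as the Kazlauskas rule requires for the fast enantiomer, so alcohol 5 should be separable from the unreacted enantiomeric acetate.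

Step 3
Reactants: 5 hydroxy ketone; 6 allylmagnesium bromide
Product: 7 (1R,2S,4R,7R)-2-allyl-3,3-dimethoxy-6-methylbicyclo[2.2.2]oct-5-ene-2,7-diol (allyl syn to the C5=C6 bridge)
Conditions: C3H5MgBr (3 equiv), THF, −78 °C, 5 added to the reagent; then H2O (pH 7 buffer)
Reagents that add atoms: allylmagnesium bromide 6 (C=CC[Mg]Br)
Why: Grignard 1,2-addition in which the first equivalent deprotonates the hydroxyl group and the second adds to the C2 ketone at low temperature faster than the β-alkoxy ketone can cleave by retro-aldol reaction, from the face syn to the C5=C6 bridge (less hindered than the face under the C7–C8 bridge); the configuration of the new carbinol carbon is of no consequence because C2 becomes a radical in step 6.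

Step 4
Reactants: 7 diol
Product: 8 (1S,2S,4R)-2-allyl-2-hydroxy-3,3-dimethoxy-6-methylbicyclo[2.2.2]oct-5-en-7-one
Conditions: Dess–Martin periodinane (1.2 equiv), CH2Cl2, 0 °C → rt
Reagents that add atoms: none
Why: Dess–Martin oxidation converts only the secondary alcohol, under non-basic conditions that spare the tertiary alcohol and do not expose the β-hydroxy ketone to retro-aldol cleavage; the α-carbon C1 is a bridgehead and cannot epimerise.

Step 5
Reactants: 8 keto alcohol
Product: 9 (1S,2S,4R)-2-allyl-3,3-dimethoxy-6-methyl-7-oxobicyclo[2.2.2]oct-5-en-2-yl methyl oxalate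
Conditions: ClCOCO2Me (2 equiv), Et3N (3 equiv), DMAP (0.2 equiv), CH2Cl2, 0 °C → rt
Reagents that add atoms: methyl chlorooxoacetate (COC(=O)C(Cl)=O)
Why: DMAP-catalysed acylation of the hindered tertiary alcohol by a small, very electrophilic acid chloride; β-elimination of the new ester toward the bridgehead C1 is not possible.

Step 6
Reactants: 9 tertiary methyl oxalate
Product: 12 (1S,5R)-1-allyl-8,8-dimethoxy-7-methylbicyclo[3.2.1]oct-6-en-3-one, via tertiary radical 10 (not isolated), via α-keto radical 11 (not isolated)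
Conditions: Bu3SnH (1.5 equiv) and AIBN (0.2 equiv) in PhMe added by syringe pump over 8 h to 9 in PhMe (0.005 M), reflux
Reagents that add atoms: none
Why: The stannyl radical adds to the oxalate carbonyl and C–O β-scission (tin hydride deoxygenation of a tertiary methyl oxalate) releases tertiary radical 10, which is homoallylic to the ring alkene; it closes 3-exo-trig onto the methyl-bearing vinyl carbon (future C7) and the cyclopropylcarbinyl radical reopens by breaking the old C2–C7 bond, so that C7 has moved from C2 to C1 and the ketone-stabilised radical 11 takes hydrogen from Bu3SnH. The closest known reaction is the homoallyl–cyclopropylcarbinyl–homoallyl rearrangement of bicyclo[2.2.2]oct-5-en-2-yl radicals into carbonyl-stabilised bicyclo[3.2.1]oct-6-enyl radicals. The ring formed is the five-membered ring C1–C7–C6–C5–C8, by 3-exo-trig closure followed by ring opening (net 1,2-shift), which turns the bicyclo[2.2.2]octene into the bicyclo[3.2.1]oct-6-ene. The one new stereocenter, C1, is fixed by bridgehead C5, because the migrating carbon stays on the cage and can bond to C1 from one side only; the carbinol configuration of 9 is erased. The step needs the shift to outrun hydrogen transfer to 10, which slow stannane addition at high dilution and the gain of an α-keto radical should secure. It also needs vinyl migration to outrun the possible 1,2-shift of the C3 acyl carbon, which rests on the markedly higher migratory aptitude of vinyl over acyl groups in 1,2-shifts of carbon radicals.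

Step 7
Reactants: 12 bicyclo[3.2.1]octenone; 13 3,4-dimethoxyphenylboronic acid
Product: 14 (1S,5R,6S,7S)-1-allyl-6-(3,4-dimethoxyphenyl)-8,8-dimethoxy-7-methylbicyclo[3.2.1]octan-3-one (aryl exo, methyl endo)
Conditions: 13 (2.5 equiv), [Rh(cod)OH]2 (2.5 mol %), 1,4-dioxane/H2O (10:1), 60 °C
Reagents that add atoms: 3,4-dimethoxyphenylboronic acid 13 (OB(O)c1ccc(OC)c(OC)c1)
Why: Rhodium-catalysed hydroarylation of a strained bicyclic alkene: the aryl complex of monovalent rhodium adds syn across C6=C7 from the exo face (the endo face lies over the C2–C4 bridge), with aryl on the less substituted C6 and rhodium on C7, and protonolysis with retention leaves H exo and methyl endo at C7; the unstrained allyl alkene and the ketone should not react.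

Step 8
Reactants: 14 aryl ketone
Product: 16 (1S,4R,5S,6S,7S)-1-allyl-6-(3,4-dimethoxyphenyl)-4-hydroxy-8,8-dimethoxy-7-methylbicyclo[3.2.1]octan-3-one, via potassium enolate 15 (not isolated)
Conditions: KN(SiMe3)2 (1.2 equiv), THF, −78 °C; 2-(benzenesulfonyl)-3-phenyloxaziridine (1.5 equiv), −78 °C; then AcOH
Reagents that add atoms: 2-(benzenesulfonyl)-3-phenyloxaziridine (O=S(=O)(c1ccccc1)N1OC1c1ccccc1)
Why: Kinetic deprotonation by the bulky amide at C4, whose neighbour C5 carries hydrogen, in preference to C2 next to quaternary C1, followed by Davis oxidation of enolate 15; the oxidant should approach anti to the C8 methoxy group that lies over the three-carbon bridge, but the C4 configuration is erased in step 9.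

Step 9
Reactants: 16 α-hydroxy ketone
Product: 18 (1R,5S,6S,7S)-1-allyl-6-(3,4-dimethoxyphenyl)-3-hydroxy-8,8-dimethoxy-7-methylbicyclo[3.2.1]oct-2-en-4-one, via 3,4-dione 17 (not isolated)
Conditions: Dess–Martin periodinane (1.3 equiv), CH2Cl2, rt
Reagents that add atoms: none
Why: Dess–Martin oxidation of the α-ketol gives dione 17, which can enolise only toward C2 because C5 is a bridgehead (Bredt's rule), so a single diosphenol results.

Step 10
Reactants: 18 diosphenol
Product: 19 (1R,5S,6S,7S)-1-allyl-6-(3,4-dimethoxyphenyl)-3,8,8-trimethoxy-7-methylbicyclo[3.2.1]oct-2-en-4-one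
Conditions: MeI (3 equiv), K2CO3 (2 equiv), acetone, 40 °C
Reagents that add atoms: iodomethane (CI)
Why: Williamson O-methylation of the acidic enol of a cyclic 1,2-dione, which reacts at oxygen with methyl iodide and carbonate.

Step 11
Reactants: 19 ketal enone
Product: 20 (1R,5R,6S,7S)-1-allyl-6-(3,4-dimethoxyphenyl)-3-methoxy-7-methylbicyclo[3.2.1]oct-2-ene-4,8-dione
Conditions: TFA/H2O (4:1), CH2Cl2, 0 °C → rt
Reagents that add atoms: water (O)
Why: Acid-catalysed hydrolysis of the dimethyl ketal; the α-methoxy enone should survive because protonation at C2 would place a cation next to the C4 carbonyl group, and the allyl group is inert.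

Step 12
Reactants: 20 enedione
Product: 21 (1R,4R,5S,6S,7S)-1-allyl-6-(3,4-dimethoxyphenyl)-4-hydroxy-3-methoxy-7-methylbicyclo[3.2.1]oct-2-en-8-one (target)
Conditions: NaBH4 (1.0 equiv), CeCl3·7H2O (1.1 equiv), MeOH, −78 °C; pH 7 buffer
Reagents that add atoms: none
Why: Luche 1,2-reduction: cerium activates the conjugated α-methoxy ketone at C4, which should be reduced faster than the bridging C8 ketone next to quaternary C1, and hydride enters from the face of the now trigonal one-carbon bridge because the other face is screened by the C6–C7 bridge, which sets the C4 hydroxyl syn to the two-carbon bridge.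

**Compound list**

1 | 2-methoxy-5-methylphenol | COc1ccc(C)cc1O | starting material
2 | vinyl acetate | C=COC(C)=O | starting material
3 | 6,6-dimethoxy-3-methylcyclohexa-2,4-dien-1-one | COC1(OC)C=CC(C)=CC1=O | intermediate
4 | (1RS,4RS,7RS)-3,3-dimethoxy-6-methyl-2-oxobicyclo[2.2.2]oct-5-en-7-yl acetate (racemate; the enantiomer carried forward is drawn) | CC(=O)O[C@@H]1C[C@@H]2C=C(C)[C@H]1C(=O)C2(OC)OC | intermediate
5 | (1R,4R,7R)-7-hydroxy-3,3-dimethoxy-6-methylbicyclo[2.2.2]oct-5-en-2-one | O[C@@H]1C[C@@H]2C=C(C)[C@H]1C(=O)C2(OC)OC | intermediate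
6 | allylmagnesium bromide | C=CC[Mg]Br | starting material
7 | (1R,2S,4R,7R)-2-allyl-3,3-dimethoxy-6-methylbicyclo[2.2.2]oct-5-ene-2,7-diol | C=CC[C@]1(O)[C@H]2[C@H](O)C[C@@H](C1(OC)OC)C=C2C | intermediate
8 | (1S,2S,4R)-2-allyl-2-hydroxy-3,3-dimethoxy-6-methylbicyclo[2.2.2]oct-5-en-7-one | C=CC[C@]1(O)[C@H]2C(=O)C[C@@H](C1(OC)OC)C=C2C | intermediate
9 | (1S,2S,4R)-2-allyl-3,3-dimethoxy-6-methyl-7-oxobicyclo[2.2.2]oct-5-en-2-yl methyl oxalate | C=CC[C@]1(OC(=O)C(=O)OC)[C@H]2C(=O)C[C@@H](C1(OC)OC)C=C2C | intermediate
10 | 2-allyl-3,3-dimethoxy-6-methyl-7-oxobicyclo[2.2.2]oct-5-en-2-yl radical | C=CC[C]1[C@H]2C(=O)C[C@@H](C1(OC)OC)C=C2C | intermediate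
11 | 1-allyl-8,8-dimethoxy-7-methyl-3-oxobicyclo[3.2.1]oct-6-en-2-yl radical | C=CC[C@@]12[CH]C(=O)C[C@@H](C1(OC)OC)C=C2C | intermediate
12 | (1S,5R)-1-allyl-8,8-dimethoxy-7-methylbicyclo[3.2.1]oct-6-en-3-one | C=CC[C@@]12CC(=O)C[C@@H](C1(OC)OC)C=C2C | intermediate
13 | 3,4-dimethoxyphenylboronic acid | OB(O)c1ccc(OC)c(OC)c1 | starting material
14 | (1S,5R,6S,7S)-1-allyl-6-(3,4-dimethoxyphenyl)-8,8-dimethoxy-7-methylbicyclo[3.2.1]octan-3-one | C=CC[C@@]12CC(=O)C[C@@H](C1(OC)OC)[C@@H](c1ccc(OC)c(OC)c1)[C@@H]2C | intermediate
15 | potassium enolate of 14 (C3–O, C3=C4) | C=CC[C@@]12CC([O-])=C[C@@H](C1(OC)OC)[C@@H](c1ccc(OC)c(OC)c1)[C@@H]2C.[K+] | intermediate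
16 | (1S,4R,5S,6S,7S)-1-allyl-6-(3,4-dimethoxyphenyl)-4-hydroxy-8,8-dimethoxy-7-methylbicyclo[3.2.1]octan-3-one | C=CC[C@@]12CC(=O)[C@H](O)[C@@H](C1(OC)OC)[C@@H](c1ccc(OC)c(OC)c1)[C@@H]2C | intermediate
17 | (1S,5S,6S,7S)-1-allyl-6-(3,4-dimethoxyphenyl)-8,8-dimethoxy-7-methylbicyclo[3.2.1]octane-3,4-dione | C=CC[C@@]12CC(=O)C(=O)[C@@H](C1(OC)OC)[C@@H](c1ccc(OC)c(OC)c1)[C@@H]2C | intermediate
18 | (1R,5S,6S,7S)-1-allyl-6-(3,4-dimethoxyphenyl)-3-hydroxy-8,8-dimethoxy-7-methylbicyclo[3.2.1]oct-2-en-4-one | C=CC[C@@]12C=C(O)C(=O)[C@@H](C1(OC)OC)[C@@H](c1ccc(OC)c(OC)c1)[C@@H]2C | intermediate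
19 | (1R,5S,6S,7S)-1-allyl-6-(3,4-dimethoxyphenyl)-3,8,8-trimethoxy-7-methylbicyclo[3.2.1]oct-2-en-4-one | C=CC[C@@]12C=C(OC)C(=O)[C@@H](C1(OC)OC)[C@@H](c1ccc(OC)c(OC)c1)[C@@H]2C | intermediate
20 | (1R,5R,6S,7S)-1-allyl-6-(3,4-dimethoxyphenyl)-3-methoxy-7-methylbicyclo[3.2.1]oct-2-ene-4,8-dione | C=CC[C@@]12C=C(OC)C(=O)[C@@H](C1=O)[C@@H](c1ccc(OC)c(OC)c1)[C@@H]2C | intermediate
21 | (1R,4R,5S,6S,7S)-1-allyl-6-(3,4-dimethoxyphenyl)-4-hydroxy-3-methoxy-7-methylbicyclo[3.2.1]oct-2-en-8-one | C=CC[C@@]12C=C(OC)[C@H](O)[C@@H](C1=O)[C@@H](c1ccc(OC)c(OC)c1)[C@@H]2C | target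

**Step count**

Total steps: 12. Longest linear sequence: 12 steps (from 1).

**Steps most likely to fail**

Step 6. What may go wrong: hydrogen transfer from the stannane to radical 10 before the vinyl shift, or competing 1,2-migration of the C3 acyl carbon at reflux temperature. The fallback sets out from 9. Its methyl ester is cleaved selectively with CsOH (1 equiv, THF/H2O) to the caesium oxalate F1. F1 is irradiated with blue light in the presence of Ir[dF(CF3)ppy]2(dtbbpy)PF6 in DME/DMF containing water at room temperature. Oxidation of the carboxylate by the excited trivalent iridium complex and loss of two molecules of CO2 should give radical 10 with no hydrogen-atom donor present. After the shift, radical 11 is reduced by the divalent iridium species to the enolate, which is protonated by water. The route is rejoined at 12. The lower temperature should also favour the lower-barrier vinyl migration.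

Step 7. What may go wrong: slow or endo-selective carbometalation, because the C8 methoxy group lying over C6=C7 screens the exo face of the trisubstituted alkene. The fallback sets out from 12. The ketal is hydrolysed first (aqueous TFA) to the 3,8-dione F2, in which C8 is trigonal and the exo face is open. Hydroarylation of F2 with 13 under the conditions of step 7 should give the aryl dione F3. The C8 ketone has only bridgehead α-carbons and cannot enolise, so the reagents of steps 8 to 10 are applied unchanged: hydroxylation to the 4-hydroxy dione F4, oxidation to the diosphenol F5, and O-methylation. The route is rejoined at 20, and the separate hydrolysis of step 11 is no longer needed.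

Step 8. What may go wrong: competing deprotonation at C2, or proton exchange between enolate and ketone, so that oxygen is also introduced at C2. The fallback sets out from 14. Claisen formylation under equilibrating conditions (HCO2Et, NaH, THF) should place the new carbon at the less hindered C4 and give the hydroxymethylene ketone F6. Deformylative diazo transfer (4-methylbenzenesulfonyl azide, Et3N, MeCN) then gives the 4-diazo-3-ketone F7. Oxidation of the diazo group with dimethyldioxirane in acetone at −78 °C gives dione 17, which enolises. The route is rejoined at 18.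

**Further compounds**

F1 | step 6 | caesium 2-[(2-allyl-3,3-dimethoxy-6-methyl-7-oxobicyclo[2.2.2]oct-5-en-2-yl)oxy]-2-oxoacetate (configuration as in 9) | C=CC[C@]1(OC(=O)C(=O)[O-])[C@H]2C(=O)C[C@@H](C1(OC)OC)C=C2C.[Cs+]
F2 | step 7 | 1-allyl-7-methylbicyclo[3.2.1]oct-6-ene-3,8-dione (bridgeheads as in 12) | C=CC[C@@]12CC(=O)C[C@@H](C1=O)C=C2C
F3 | step 7 | 1-allyl-6-exo-(3,4-dimethoxyphenyl)-7-endo-methylbicyclo[3.2.1]octane-3,8-dione | C=CC[C@@]12CC(=O)C[C@@H](C1=O)[C@@H](c1ccc(OC)c(OC)c1)[C@@H]2C
F4 | step 7 | 1-allyl-6-exo-(3,4-dimethoxyphenyl)-4-hydroxy-7-endo-methylbicyclo[3.2.1]octane-3,8-dione (hydroxyl syn to C8) | C=CC[C@@]12CC(=O)[C@@H](O)[C@@H](C1=O)[C@@H](c1ccc(OC)c(OC)c1)[C@@H]2C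
F5 | step 7 | 1-allyl-6-exo-(3,4-dimethoxyphenyl)-3-hydroxy-7-endo-methylbicyclo[3.2.1]oct-2-ene-4,8-dione | C=CC[C@@]12C=C(O)C(=O)[C@@H](C1=O)[C@@H](c1ccc(OC)c(OC)c1)[C@@H]2C
F6 | step 8 | 1-allyl-6-exo-(3,4-dimethoxyphenyl)-4-(hydroxymethylene)-8,8-dimethoxy-7-endo-methylbicyclo[3.2.1]octan-3-one (chelated enol) | C=CC[C@@]12CC(=O)/C(=C\O)[C@@H](C1(OC)OC)[C@@H](c1ccc(OC)c(OC)c1)[C@@H]2C
F7 | step 8 | 1-allyl-4-diazo-6-exo-(3,4-dimethoxyphenyl)-8,8-dimethoxy-7-endo-methylbicyclo[3.2.1]octan-3-one | C=CC[C@@]12CC(=O)C(=[N+]=[N-])[C@@H](C1(OC)OC)[C@@H](c1ccc(OC)c(OC)c1)[C@@H]2C
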